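**Retrosynthetic overview**
- Target ⇒ (2S)-2-(5-methylhex-4-enoyl)dihydrofuran ketone: the C1'–CH3 bond is cut, and a chelation-controlled MeMgBr addition sets C1'.
- Ketone ⇒ acyl trione + formaldehyde + 1-chloro-6-methylhept-5-en-2-one: a one-pot Knoevenagel / chiral ammonium ylide [4+1] annulation cuts C3a–C3, C3–C2 and O1–C2 and sets C2.
- Feature used: ring B (O1, C2, C3, C3a, C7a) is the O-alkylated enol of the C4/C7a 1,3-dione of ring A. Only a methylene (C3) and a methine (C2) lie between enol carbon C3a and enol oxygen O1, and C2 carries C1', which can be held as a ketone. C3 is therefore formaldehyde and C2 an acyl-stabilised ylide carbon.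
- Acyl trione ⇒ phloroglucinol + 2-methylpropanoyl chloride (Friedel–Crafts acylation, dearomative gem-dimethylation). Chloroketone ⇒ 2-methylbut-3-en-2-ol + triethyl orthoacetate (Johnson–Claisen, chloromethylation of the ester).
- Ring order: ring A is the phloroglucinol ring throughout; ring B is the only ring formed, in the key step.

Key step: step 5

Assumption: the route is written for the pseudo-enantiomer of the cinchona amine that favours the (2S)-dihydrofuran; the sense of induction is not assigned in advance.
Assumption: the triones are drawn as triketo forms and the two benzofurandiones as the exocyclic-enol tautomer of the target SMILES; all are freely interconverting enol tautomers.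

**Step 1**
Reactants: 1 phloroglucinol (benzene-1,3,5-triol); 2 2-methylpropanoyl chloride
Product: 3 2-methyl-1-(2,4,6-trihydroxyphenyl)propan-1-one
Conditions: AlCl3 (4 equiv), PhNO2/CH2Cl2, 0 °C to 50 °C; ice/aq HCl
Reagents that add atoms: none
Why: Friedel–Crafts acylation of the very electron-rich arene should stop after one acyl group, because the aryl ketone–AlCl3 complex is deactivated toward a second acylation.

**Step 2**
Reactants: 3 2-methyl-1-(2,4,6-trihydroxyphenyl)propan-1-one
Product: 4 4,4-dimethyl-2-(2-methylpropanoyl)cyclohexane-1,3,5-trione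
Conditions: NaOMe (3.5 equiv), MeI (2.2 equiv), MeOH, 0 °C to rt; aq HCl; chromatography
Reagents that add atoms: iodomethane, CI
Why: Dearomative C-methylation of the phloroglucinol polyanion: the first methyl group makes the carbon that bears it the most nucleophilic ring position, so the second methyl is expected to enter there and lock the ring as the gem-dimethyl trione, with MeI held near two equivalents to hold back a third methylation at C6.

**Step 3**
Reactants: 5 2-methylbut-3-en-2-ol; 6 triethyl orthoacetate
Product: 7 ethyl 5-methylhex-4-enoate
Conditions: EtCO2H (cat.), neat 6 (excess), 140 °C, EtOH distilled off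
Reagents that add atoms: none
Why: Johnson–Claisen rearrangement: the mixed ketene acetal of the tertiary allylic alcohol undergoes a [3,3] shift that places the new C–C bond at the vinyl terminus and leaves the trisubstituted alkene.

**Step 4**
Reactants: 7 ethyl 5-methylhex-4-enoate
Product: 8 1-chloro-6-methylhept-5-en-2-one
Conditions: ICH2Cl (1.5 equiv), MeLi·LiBr (1.5 equiv, slow addition), THF, −78 °C; AcOH/THF quench at −78 °C
Reagents that add atoms: chloroiodomethane, ClCI
Why: Chloromethylation of an ester with chloromethyllithium made in situ by iodine–lithium exchange (ester to α-chloroketone homologation): the lithium hemiketal of the first addition is stabilised by the chloromethyl group at −78 °C and collapses to the ketone only on the cold acidic quench, so a second addition should be avoided.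

**Step 5**
Reactants: 4 4,4-dimethyl-2-(2-methylpropanoyl)cyclohexane-1,3,5-trione; 8 1-chloro-6-methylhept-5-en-2-one; 9 formaldehyde (used as paraformaldehyde)
Product: 13 (2S,7Z)-7-(1-hydroxy-2-methylpropylidene)-5,5-dimethyl-2-(5-methylhex-4-enoyl)-2,3-dihydro-1-benzofuran-4,6(5H,7H)-dione, via cinchona ammonium salt 10 (not isolated), via methylene trione 11 (not isolated), via betaine 12 (not isolated)
Conditions: 8 (1.2 equiv), 9-O-methylquinine or 9-O-methylquinidine (1.25 equiv, the one that gives (2S)-13), NaI (10 mol%), MeCN, rt; then (CH2O)n (2 equiv), Cs2CO3 (3 equiv), 0 °C, 4 added slowly in MeCN, 0 °C to rt; aq citric acid (amine recovered from the aqueous phase)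
Reagents that add atoms: none
Why: Cs2CO3 converts the preformed salt 10 into its ketone-stabilised ylide and drives Knoevenagel condensation of formaldehyde at C6 of 4, the only ring carbon with two hydrogens, to the methylene oxa-diene 11 (C3a–C3); Michael addition of the ylide carbon to the exocyclic CH2 gives betaine 12 (C3–C2), whose enolate oxygen displaces the quinuclidine by SN2 attack with inversion (O1–C2) and sets the amine free (should the ylide meet formaldehyde first, the α-ammonio enone formed by loss of water accepts 4 and gives the same 12). The closest known reactions are the three-component annulation of cyclic 1,3-diones, aldehydes and pyridinium or ammonium ylides to 2-acyl-2,3-dihydrofurans and the [4+1] annulation of cinchona ammonium ylides with ortho-quinone methides. Ring B is closed in the 5-exo-tet mode. C2 is the only new stereocentre and is controlled by the chiral quinuclidinium leaving group: C2–H of 12 lies between N+ and C=O, so the two C2 epimers interconvert through the ylide (Curtin–Hammett), and with the amine of the appropriate handedness the (R)-epimer, which can then place the enolate at the backside of the C–N bond away from the quinoline, is expected to close faster and give (2S)-13. The step needs O- rather than C-closure (5-exo-tet over 3-exo-tet, usual for cyclic 1,3-dione enolates), closure through the C7a oxygen rather than the C4 oxygen (in the dianion the C7a oxygen is conjugated with both enolate systems and C4–O is flanked by the quaternary C5), and capture of 11 by the ylide rather than by 4, for which 4 is added slowly to an excess of ylide and formaldehyde and no free chloroketone is left to alkylate 4 directly. Until work-up 13 is present as the cesium salt of its acyl-dione, which lowers the acidity of C2–H and guards the new centre against epimerisation.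

**Step 6**
Reactants: 13 (2S,7Z)-7-(1-hydroxy-2-methylpropylidene)-5,5-dimethyl-2-(5-methylhex-4-enoyl)-2,3-dihydro-1-benzofuran-4,6(5H,7H)-dione
Product: 14 (2S,7Z)-2-[(2R)-2-hydroxy-6-methylhept-5-en-2-yl]-7-(1-hydroxy-2-methylpropylidene)-5,5-dimethyl-2,3-dihydro-1-benzofuran-4,6(5H,7H)-dione
Conditions: MeMgBr (3 equiv), Et2O/CH2Cl2, −78 °C; aq NH4Cl
Reagents that add atoms: methylmagnesium bromide, C[Mg]Br
Why: Chelation-controlled Grignard addition (Cram chelate model): the first equivalent turns the enolised acyl-dione into its magnesium enolate, which shields the C4, C6 and isobutyryl carbonyls, and magnesium bridging O1 and the side-chain ketone oxygen then holds that C=O syn-periplanar to C2–O1, so that methyl is delivered to the ketone face on the side of C2–H, away from C3H2, which with the (2S) centre gives the (R)-carbinol.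

**Compound list**
1 | phloroglucinol (benzene-1,3,5-triol) | Oc1cc(O)cc(O)c1 | starting material
2 | 2-methylpropanoyl chloride | CC(C)C(Cl)=O | starting material
3 | 2-methyl-1-(2,4,6-trihydroxyphenyl)propan-1-one | CC(C)C(=O)c1c(O)cc(O)cc1O | intermediate
4 | 4,4-dimethyl-2-(2-methylpropanoyl)cyclohexane-1,3,5-trione | CC(C)C(=O)C1C(=O)CC(=O)C(C)(C)C1=O | intermediate
5 | 2-methylbut-3-en-2-ol | CC(C)(O)C=C | starting material
6 | triethyl orthoacetate (1,1,1-triethoxyethane) | CCOC(C)(OCC)OCC | starting material
7 | ethyl 5-methylhex-4-enoate | CCOC(=O)CCC=C(C)C | intermediate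
8 | 1-chloro-6-methylhept-5-en-2-one | CC(C)=CCCC(=O)CCl | intermediate
9 | formaldehyde (used as paraformaldehyde) | C=O | starting material
10 | N-(6-methyl-2-oxohept-5-en-1-yl)-9-O-methylquininium or -quinidinium chloride (quinuclidine nitrogen alkylated by 8; not isolated; the structures of 10, 12, F4 and F5 do not show the hand of the amine) | COC1=CC2=C(C=CN=C2C=C1)C(C3CC4CC[N+]3(CC(=O)CCC=C(C)C)CC4C=C)OC.[Cl-] | intermediate
11 | 4,4-dimethyl-6-methylidene-2-(2-methylpropanoyl)cyclohexane-1,3,5-trione (not isolated) | CC(C)C(=O)C1C(=O)C(=C)C(=O)C(C)(C)C1=O | intermediate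
12 | betaine: 9-O-methylquininium or -quinidinium whose nitrogen carries the (R)-configured future C2 (H, 5-methylhex-4-enoyl, CH2 bound to the trione enolate; not isolated) | COC1=CC2=C(C=CN=C2C=C1)C(C3CC4CC[N+]3([C@@H](C(=O)CCC=C(C)C)CC5=C([O-])/C(=C(/O)C(C)C)C(=O)C(C)(C)C5=O)CC4C=C)OC | intermediate
13 | (2S,7Z)-7-(1-hydroxy-2-methylpropylidene)-5,5-dimethyl-2-(5-methylhex-4-enoyl)-2,3-dihydro-1-benzofuran-4,6(5H,7H)-dione | CC(C)=CCCC(=O)[C@@H]1CC2=C(O1)/C(=C(/O)C(C)C)C(=O)C(C)(C)C2=O | intermediate
14 | (2S,7Z)-2-[(2R)-2-hydroxy-6-methylhept-5-en-2-yl]-7-(1-hydroxy-2-methylpropylidene)-5,5-dimethyl-2,3-dihydro-1-benzofuran-4,6(5H,7H)-dione | CC(C)=CCC[C@@](C)(O)[C@@H]1CC2=C(O1)/C(=C(/O)C(C)C)C(=O)C(C)(C)C2=O | target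

**Step count**
Total: 6 steps. Longest linear sequence: 4 steps (steps 1, 2, 5, 6 or steps 3, 4, 5, 6).

**Steps most likely to fail**

1. Step 5. Three processes may spoil it:
   - The methylene trione 11 may be captured by 4 that has not yet condensed (methylene-bis-trione formation), or may oligomerise, before the ylide reaches it.
   - The enolate of 12 may close through the C4 oxygen or through carbon.
   - The two C2-epimeric betaines may close at similar rates, or C2–H of 13 may exchange under carbonate, so that the enantiomeric purity is low.

   Fallback, by known reaction types only; it sets out from 4 and comes back to the route at 14, so that step 6 is not needed. Geraniol is epoxidised under Sharpless conditions (Ti(OiPr)4, D-(−)-diethyl tartrate, t-BuOOH, 4 Å sieves, CH2Cl2, −20 °C) to (2R,3R)-2,3-epoxygeraniol F1. Parikh–Doering oxidation (SO3·pyridine, DMSO, iPr2NEt, 0 °C) gives (2S,3R)-3-methyl-3-(4-methylpent-3-en-1-yl)oxirane-2-carbaldehyde F2. Condensation of F2 with 4 in the presence of Hantzsch ester (diethyl 2,6-dimethyl-1,4-dihydropyridine-3,5-dicarboxylate, CH2Cl2, rt; three-component reductive alkylation) gives the C6-alkylated epoxy trione F3, the alkylidene being reduced as it forms so that no methylene-bis adduct can arise. K2CO3 in MeOH then lets the C7a oxygen open the epoxide at its CH carbon (5-exo-tet, inversion at C2, C1' untouched), which should give 14 with both stereocentres taken from the epoxidation.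

2. Step 6. Magnesium may fail to bridge O1, a weakly basic vinylogous-ester oxygen, and the ketone, so that the addition follows the polar Felkin–Anh course to the C1' epimer; a sluggish addition would also leave time for enolisation toward C2. A merely low selectivity costs material only, since the two C1' epimers are diastereomers and can be separated; a reversed preference is answered by exchanging the roles of the two carbon groups.

   Fallback; it sets out from 4 and 9 and comes back at 14. Under the conditions of step 5 with chloroacetone in place of 8, N-(2-oxopropyl)-9-O-methylquininium or -quinidinium chloride F4 (pseudo-enantiomer as required for 2S) forms and its ylide adds to 11 to give the betaine F5, which closes to (2S,7Z)-2-acetyl-7-(1-hydroxy-2-methylpropylidene)-5,5-dimethyl-2,3-dihydro-1-benzofuran-4,6(5H,7H)-dione F6. Addition of (4-methylpent-3-en-1-yl)magnesium bromide F7 (3 equiv, from 5-bromo-2-methylpent-2-ene and Mg in THF) in THF at −78 °C then brings in the homoprenyl group on the non-chelated face, which with the methyl ketone corresponds to the (R)-carbinol of 14.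

3. Step 2. The methylation may not stop cleanly: a third methyl group may enter at C6, the second methyl may go to the other ring CH (aromatic 3,5-dimethyl isomer), or oxygen may be methylated, so that 4 has to be separated from closely related by-products.

   Fallback; it sets out from 2 and comes back at 4. Methyl 2,4,6-trihydroxybenzoate is acylated with 2 (AlCl3, PhNO2, 50 °C) to methyl 2,4,6-trihydroxy-3-(2-methylpropanoyl)benzoate F8, in which only one ring CH is left. NaOMe/MeI in MeOH can therefore place both methyl groups only there and gives methyl 3,3-dimethyl-5-(2-methylpropanoyl)-2,4,6-trioxocyclohexane-1-carboxylate F9. Krapcho dealkoxycarbonylation (LiCl, wet DMSO, 120 °C) removes the blocking ester and gives 4.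

**Further compounds**
F1 | step 5 | [(2R,3R)-3-methyl-3-(4-methylpent-3-en-1-yl)oxiran-2-yl]methanol ((2R,3R)-2,3-epoxygeraniol) | CC(C)=CCC[C@@]1(C)O[C@@H]1CO
F2 | step 5 | (2S,3R)-3-methyl-3-(4-methylpent-3-en-1-yl)oxirane-2-carbaldehyde | CC(C)=CCC[C@@]1(C)O[C@@H]1C=O
F3 | step 5 | 4,4-dimethyl-6-{[(2R,3R)-3-methyl-3-(4-methylpent-3-en-1-yl)oxiran-2-yl]methyl}-2-(2-methylpropanoyl)cyclohexane-1,3,5-trione | CC(C)=CCC[C@@]1(C)O[C@@H]1CC2C(=O)C(C(=O)C(C)C)C(=O)C(C)(C)C2=O
F4 | step 6 | N-(2-oxopropyl)-9-O-methylquininium or -quinidinium chloride | COC1=CC2=C(C=CN=C2C=C1)C(C3CC4CC[N+]3(CC(C)=O)CC4C=C)OC.[Cl-]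
F5 | step 6 | betaine: 9-O-methylquininium or -quinidinium whose nitrogen carries the (R)-configured carbon bearing H, acetyl and the CH2 bound to the trione enolate | COC1=CC2=C(C=CN=C2C=C1)C(C3CC4CC[N+]3([C@@H](C(C)=O)CC5=C([O-])/C(=C(/O)C(C)C)C(=O)C(C)(C)C5=O)CC4C=C)OC
F6 | step 6 | (2S,7Z)-2-acetyl-7-(1-hydroxy-2-methylpropylidene)-5,5-dimethyl-2,3-dihydro-1-benzofuran-4,6(5H,7H)-dione | CC(=O)[C@@H]1CC2=C(O1)/C(=C(/O)C(C)C)C(=O)C(C)(C)C2=O
F7 | step 6 | (4-methylpent-3-en-1-yl)magnesium bromide | CC(C)=CCC[Mg]Br
F8 | step 2 | methyl 2,4,6-trihydroxy-3-(2-methylpropanoyl)benzoate | COC(=O)c1c(O)cc(O)c(C(=O)C(C)C)c1O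
F9 | step 2 | methyl 3,3-dimethyl-5-(2-methylpropanoyl)-2,4,6-trioxocyclohexane-1-carboxylate | COC(=O)C1C(=O)C(C(=O)C(C)C)C(=O)C(C)(C)C1=O
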